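**Remark on the chemistry:** the target has no stereocentre and no stereogenic axis, so it is achiral and the question of a single enantiomer does not arise. The sp3 centres in 3, 4, 5, 11 and 13 are formed racemic and are all erased before the target.

## Retrosynthetic overview

- The A ring (C4a, C5, C6, C7, C8, C8a) is made last, not bought: its four contiguous oxygenated carbons C5–C8 are the four carbons of dimethyl squarate, and C4a=C8a is the C5=C6 bond of a monocyclic 4-pyranone.
- Target 15 ⇐ 5,8-dihydroxy-3,6,7-trimethoxyflavone 14 (two O-methylations) ⇐ cyclobutenone 11 by thermal 4π-opening/6π-closure, which forms C8–C8a and the whole benzene ring.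
- 11 ⇐ C4a–C5 bond: 5-magnesiated 3-methoxy-2-phenyl-4-pyranone (from iodide 8) + dimethyl squarate 9.
- Pyranone 7 (C ring already carrying the 3-OMe and the phenyl B ring) ⇐ furan-2-yl(phenyl)methanol 3 by oxidative furan-to-pyranone ring expansion ⇐ furfural + PhMgBr.
- Order of ring formation: C ring (γ-pyrone, from a furan) first, A ring (benzene) last; the B ring is bought.

Key step: step 6

## Route

**Step 1**
Reactants: 1 furfural; 2 phenylmagnesium bromide
Product: 3 furan-2-yl(phenyl)methanol (racemic)
Conditions: PhMgBr (1.1 equiv), THF, 0 °C → rt; then sat. aq NH4Cl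
Reagents that add atoms: none
Why: Grignard 1,2-addition to the aldehyde should give the secondary furyl carbinol; the new stereocentre is racemic and becomes sp2 in step 2.

**Step 2**
Reactants: 3 furan-2-yl(phenyl)methanol
Product: 6 3-hydroxy-2-phenyl-4H-pyran-4-one, via Achmatowicz pyranone 4 (not isolated), via 4-bromopyranone 5 (not isolated)
Conditions: Br2 (2.05 equiv), H2O–MeCN, −10 → 5 °C; then MeCN stripped, 90 °C
Reagents that add atoms: water, O
Why: The first equivalent of bromine should effect the Achmatowicz ring expansion to 4, the second should brominate the enone C4=C5 bond (addition–elimination) to 5, and the HBr formed should drive the hydrolytic rearrangement on heating (the halogen-mediated one-pot route known for maltol-type 3-hydroxy-4-pyranones), the acidic benzylic C2–H assisting the enolisation.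

**Step 3**
Reactants: 6 3-hydroxy-2-phenyl-4H-pyran-4-one
Product: 7 3-methoxy-2-phenyl-4H-pyran-4-one
Conditions: MeI, K2CO3, acetone, reflux
Reagents that add atoms: iodomethane, CI
Why: Williamson O-methylation of the acidic enolic 3-OH installs the 3-OMe of the target early and removes the only acidic proton before the organometallic step.

**Step 4**
Reactants: 7 3-methoxy-2-phenyl-4H-pyran-4-one
Product: 8 5-iodo-3-methoxy-2-phenyl-4H-pyran-4-one
Conditions: NIS (1.1 equiv), TFA (0.3 equiv), MeCN, 50 °C, dark
Reagents that add atoms: N-iodosuccinimide, O=C1CCC(=O)N1I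
Why: Electrophilic iodination should occur at C5, the only nucleophilic ring carbon (β-carbon of the O1–C6=C5 enol ether, α to C4=O), since C2 and C3 are blocked, C6 is electrophilic and the phenyl ring is deactivated.

**Step 5**
Reactants: 8 5-iodo-3-methoxy-2-phenyl-4H-pyran-4-one; 9 dimethyl squarate (3,4-dimethoxycyclobut-3-ene-1,2-dione)
Product: 11 4-hydroxy-2,3-dimethoxy-4-(5-methoxy-4-oxo-6-phenyl-4H-pyran-3-yl)cyclobut-2-en-1-one (racemic), via pyranonyl Grignard reagent 10 (not isolated)
Conditions: i-PrMgCl·LiCl (1.05 equiv), THF, −40 °C; then 9 (1.1 equiv), −78 → −30 °C; sat. aq NH4Cl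
Reagents that add atoms: none
Why: Iodine–magnesium exchange on a cyclic α-iodo-β-alkoxy enone is fast at low temperature and gives a carbonyl-chelated alkenyl Grignard reagent, whose 1,2-addition to one of the two equivalent squarate carbonyls (the standard entry to Moore substrates) forms the C4a–C5 bond; the carbinol centre is racemic and is destroyed in step 6.

**Step 6**
Reactants: 11 4-hydroxy-2,3-dimethoxy-4-(5-methoxy-4-oxo-6-phenyl-4H-pyran-3-yl)cyclobut-2-en-1-one
Product: 14 5,8-dihydroxy-3,6,7-trimethoxyflavone, via (Z)-dienylketene 12 (not isolated), via cyclohexadienone 13 (not isolated)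
Conditions: degassed PhMe (0.02 M), 110 °C, Ar
Reagents that add atoms: none
Why: Heating should open the cyclobutenone by conrotatory 4π-electrocyclic cleavage of the C(=O)–C(OH) bond, the donor hydroxyl rotating outward so that the pyranonyl group ends up cis to the ketene in dienylketene 12. The ketene C=C, the C(OMe)=C(OH) bond and the pyranone C5=C6 bond then form a hexatriene that should close by thermal disrotatory 6π-electrocyclisation, making the C8–C8a bond and with it the six-membered A ring (cyclohexadienone 13). Enolisation of 13 (H from C8a to the ketene-derived oxygen) aromatises the A ring and restores the γ-pyrone, which supplies the driving force. The closest known reaction type is the Moore rearrangement of squarate-derived 4-alkenyl- and 4-(hetero)aryl-4-hydroxycyclobutenones to hydroquinones. No stereocentre survives, because the carbinol centre of 11 and the sp3 C8a of 13 both become sp2. The selectivity needed is outward rotation of OH (inward rotation would let the hydroxyl trap the ketene as a butenolide), which the donor character of OH secures; the ring-fusion regiochemistry is fixed because C6 is the only free terminus of the pyranone alkene, and oxygen is excluded to keep 14 from oxidising to the quinone.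

**Step 7**
Reactants: 14 5,8-dihydroxy-3,6,7-trimethoxyflavone
Product: 15 3,5,6,7,8-pentamethoxyflavone
Conditions: Me2SO4 (5 equiv), K2CO3 (6 equiv), acetone, reflux, Ar
Reagents that add atoms: dimethyl sulfate, COS(=O)(=O)OC
Why: Exhaustive Williamson methylation should cap the free 8-OH and, with excess reagent and prolonged reflux, the chelated 5-OH, while argon keeps the hydroquinone from oxidising before it is alkylated.

## Compound list

1 | furfural | O=Cc1ccco1 | starting material
2 | phenylmagnesium bromide | Br[Mg]c1ccccc1 | starting material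
3 | furan-2-yl(phenyl)methanol (racemic) | OC(c1ccccc1)c1ccco1 | intermediate
4 | 6-hydroxy-2-phenyl-2H-pyran-3(6H)-one (Achmatowicz pyranone, diastereomer mixture, not isolated) | O=C1C=CC(O)OC1c1ccccc1 | intermediate
5 | 4-bromo-6-hydroxy-2-phenyl-2H-pyran-3(6H)-one (diastereomer mixture, not isolated) | O=C1C(Br)=CC(O)OC1c1ccccc1 | intermediate
6 | 3-hydroxy-2-phenyl-4H-pyran-4-one | Oc1c(-c2ccccc2)occc1=O | intermediate
7 | 3-methoxy-2-phenyl-4H-pyran-4-one | COc1c(-c2ccccc2)occc1=O | intermediate
8 | 5-iodo-3-methoxy-2-phenyl-4H-pyran-4-one | COc1c(-c2ccccc2)occ(I)c1=O | intermediate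
9 | dimethyl squarate (3,4-dimethoxycyclobut-3-ene-1,2-dione) | COC1=C(OC)C(=O)C1=O | starting material
10 | (5-methoxy-4-oxo-6-phenyl-4H-pyran-3-yl)magnesium chloride (not isolated) | COc1c(-c2ccccc2)occ([Mg]Cl)c1=O | intermediate
11 | 4-hydroxy-2,3-dimethoxy-4-(5-methoxy-4-oxo-6-phenyl-4H-pyran-3-yl)cyclobut-2-en-1-one (racemic) | COC1=C(OC)C(O)(c2coc(-c3ccccc3)c(OC)c2=O)C1=O | intermediate
12 | (3Z)-4-hydroxy-2,3-dimethoxy-4-(5-methoxy-4-oxo-6-phenyl-4H-pyran-3-yl)buta-1,3-dien-1-one (dienylketene, not isolated) | O=C=C(OC)/C(OC)=C(/O)c1coc(-c2ccccc2)c(OC)c1=O | intermediate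
13 | 5-hydroxy-3,6,7-trimethoxy-2-phenyl-4H-chromene-4,8(8aH)-dione (cyclohexadienone, racemic, not isolated) | O=C1C(OC)=C(OC)C(O)=C2C(=O)C(OC)=C(c3ccccc3)OC12 | intermediate
14 | 5,8-dihydroxy-3,6,7-trimethoxyflavone (5,8-dihydroxy-3,6,7-trimethoxy-2-phenyl-4H-chromen-4-one) | COc1c(OC)c(O)c2c(=O)c(OC)c(-c3ccccc3)oc2c1O | intermediate
15 | 3,5,6,7,8-pentamethoxyflavone (3,5,6,7,8-pentamethoxy-2-phenyl-4H-chromen-4-one) | COc1c(OC)c(OC)c2c(=O)c(OC)c(-c3ccccc3)oc2c1OC | target

## Step count and risks

Total step count: 7. Longest linear sequence: 7 steps (1 → 15); squarate 9 enters as a purchased building block in step 5.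

**Steps most likely to fail**

1. Step 5. The α-magnesiated pyranone 10 carries the ring oxygen β to the metal. It may fragment by β-elimination (ring opening), or it may add too slowly to the squarate to outrun its own decomposition. The fallback sets out from 7 and reverses the site of metalation. Deprotonation of 7 at C6, the vinylic C–H next to the ring oxygen (TMPMgCl·LiCl, THF, −40 °C), should give (5-methoxy-4-oxo-6-phenyl-4H-pyran-2-yl)magnesium chloride F1, which has no β-leaving group. Addition to 9 and NH4Cl quench should give the regioisomeric carbinol 4-hydroxy-2,3-dimethoxy-4-(5-methoxy-4-oxo-6-phenyl-4H-pyran-2-yl)cyclobut-2-en-1-one F2, in which the addition has formed the C8–C8a bond. Thermolysis as in step 6 should pass through the dienylketene (3Z)-4-hydroxy-2,3-dimethoxy-4-(5-methoxy-4-oxo-6-phenyl-4H-pyran-2-yl)buta-1,3-dien-1-one F3 and, by 6π-closure onto C5 of the pyranone (now forming C4a–C5), through the cyclohexadienone 8-hydroxy-3,6,7-trimethoxy-2-phenyl-4H-chromene-4,5(4aH)-dione F4. F4 tautomerises to the same hydroquinone, so the route is rejoined at 14.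

2. Step 6. The 6π-closure onto the electron-poor pyranone alkene may be slow, which leaves time for the hydroxyl to trap the ketene as a butenolide, and the hydroquinone may oxidise or degrade at the reaction temperature. The fallback sets out from 11 and runs the ring expansion on a substrate without a free hydroxyl. Purdie methylation of the tertiary alcohol (MeI, Ag2O, MeCN, rt) should give 2,3,4-trimethoxy-4-(5-methoxy-4-oxo-6-phenyl-4H-pyran-3-yl)cyclobut-2-en-1-one F5. Thermolysis (p-xylene, 140 °C) should then pass through the dienylketene (3Z)-2,3,4-trimethoxy-4-(5-methoxy-4-oxo-6-phenyl-4H-pyran-3-yl)buta-1,3-dien-1-one F6 and the cyclohexadienone 3,5,6,7-tetramethoxy-2-phenyl-4H-chromene-4,8(8aH)-dione F7 to the air-stable monophenol 8-hydroxy-3,5,6,7-tetramethoxyflavone F8, with the 5-OMe already in place. Methylation of the unchelated 8-OH (MeI, K2CO3, acetone, reflux) comes back to the route at 15.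

3. Step 2. In the one-pot procedure the electron-rich hydroxypyranone may be brominated further, and the acid-sensitive benzylic furyl carbinol and pyranone intermediates may polymerise in hot HBr. The fallback sets out from 3 and replaces halogenation by a stepwise, nucleophilic oxidation. Achmatowicz oxidation with mCPBA (CH2Cl2, 0 °C) should give 4, this time isolated. Methylation of the hemiacetal (MeI, Ag2O) should give 6-methoxy-2-phenyl-2H-pyran-3(6H)-one F9. Nucleophilic epoxidation of the enone (H2O2, cat. NaOH, MeOH, 0 °C) should give 2-methoxy-4-phenyl-3,7-dioxabicyclo[4.1.0]heptan-5-one F10. Warming F10 with an acidic resin in water–dioxane (90 °C) should open the epoxide to the 3,4-dione, eliminate methanol and enolise, which comes back to the route at 6.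

## Further compounds

F1 | step 5 | (5-methoxy-4-oxo-6-phenyl-4H-pyran-2-yl)magnesium chloride | COc1c(-c2ccccc2)oc([Mg]Cl)cc1=O
F2 | step 5 | 4-hydroxy-2,3-dimethoxy-4-(5-methoxy-4-oxo-6-phenyl-4H-pyran-2-yl)cyclobut-2-en-1-one (racemic) | COC1=C(OC)C(O)(c2cc(=O)c(OC)c(-c3ccccc3)o2)C1=O
F3 | step 5 | (3Z)-4-hydroxy-2,3-dimethoxy-4-(5-methoxy-4-oxo-6-phenyl-4H-pyran-2-yl)buta-1,3-dien-1-one | O=C=C(OC)/C(OC)=C(/O)c1cc(=O)c(OC)c(-c2ccccc2)o1
F4 | step 5 | 8-hydroxy-3,6,7-trimethoxy-2-phenyl-4H-chromene-4,5(4aH)-dione (racemic) | O=C1C(OC)=C(OC)C(O)=C2OC(c3ccccc3)=C(OC)C(=O)C12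
F5 | step 6 | 2,3,4-trimethoxy-4-(5-methoxy-4-oxo-6-phenyl-4H-pyran-3-yl)cyclobut-2-en-1-one (racemic) | COC1=C(OC)C(OC)(c2coc(-c3ccccc3)c(OC)c2=O)C1=O
F6 | step 6 | (3Z)-2,3,4-trimethoxy-4-(5-methoxy-4-oxo-6-phenyl-4H-pyran-3-yl)buta-1,3-dien-1-one | O=C=C(OC)/C(OC)=C(/OC)c1coc(-c2ccccc2)c(OC)c1=O
F7 | step 6 | 3,5,6,7-tetramethoxy-2-phenyl-4H-chromene-4,8(8aH)-dione (racemic) | O=C1C(OC)=C(OC)C(OC)=C2C(=O)C(OC)=C(c3ccccc3)OC12
F8 | step 6 | 8-hydroxy-3,5,6,7-tetramethoxyflavone | COc1c(OC)c(OC)c2c(=O)c(OC)c(-c3ccccc3)oc2c1O
F9 | step 2 | 6-methoxy-2-phenyl-2H-pyran-3(6H)-one (diastereomer mixture) | COC1C=CC(=O)C(c2ccccc2)O1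
F10 | step 2 | 2-methoxy-4-phenyl-3,7-dioxabicyclo[4.1.0]heptan-5-one (diastereomer mixture) | COC1OC(c2ccccc2)C(=O)C2OC12
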